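**Strategy.** The plan rests on cutting ring A at C5–C10. C10 bears H, sits between the oxygenated carbons C1 and C9 and is bonded to quaternary C5, exactly the array produced when an oxirane carbon is inserted into a cyclopentanol. In one operation a Lewis acid-triggered semipinacol shift moves C5 from C1 to the oxirane carbon, enlarging the five-membered ring to ring A, creating the C1 ketone and the C9 hydroxymethyl group and fixing C10. The precursor is a 2-allyl-2,3-dimethylcyclopentanol carrying an (S)-oxirane on its carbinol carbon, three steps from 2-methylcyclopentenone. Ring B is then closed by metathesis, and a trans-diaxial epoxide opening sets C7 and C8.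

Key step: step 4

Remark: eremophilane numbering is used (ring A = C1–C5 and C10, ring B = C5–C10, methyls on C4 and C5; β is the face of the C5 methyl, α the opposite face). The tertiary carbinol centre of the vinyl and oxiranyl cyclopentanols is assumed to be the epimer from vinyl attack anti to the two methyl groups; it is erased in the key step, so only the S configuration of the oxirane carbon matters.

**Step 1**
Reactants: 1 2-methylcyclopent-2-en-1-one; 2 trimethylaluminium; 3 allyl bromide
Product: 5 (2R,3S)-2,3-dimethyl-2-(prop-2-en-1-yl)cyclopentan-1-one, via aluminium enolate 4 (not isolated)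
Conditions: Cu(OTf)2 (2 mol%), binaphthol-derived phosphoramidite ligand (4 mol%, antipode chosen for the 3S sense), Et2O, −30 °C; then MeLi, −30 °C; then 3, DMPU, −30 °C → rt
Reagents that add atoms: none
Why: Copper-catalysed asymmetric conjugate addition of the methylaluminium reagent sets C4 under control of the chiral ligand, and the MeLi-activated enolate 4 is allylated anti to the new C4 methyl group (tandem conjugate addition–enolate alkylation), which sets quaternary C5 with the two methyl groups cis.

**Step 2**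
Reactants: 5 (2R,3S)-2,3-dimethyl-2-(prop-2-en-1-yl)cyclopentan-1-one; 6 vinylmagnesium bromide
Product: 7 (1S,2R,3S)-1-ethenyl-2,3-dimethyl-2-(prop-2-en-1-yl)cyclopentan-1-ol
Conditions: CeCl3 (anhydrous), THF, −78 → 0 °C
Reagents that add atoms: none
Why: Organocerium 1,2-addition suppresses enolisation of the hindered ketone, and vinyl should enter anti to the C5 and C4 methyl groups (the face carrying only the allyl CH2), placing OH cis to both methyls and trans to the allyl group.

**Step 3**
Reactants: 7 (1S,2R,3S)-1-ethenyl-2,3-dimethyl-2-(prop-2-en-1-yl)cyclopentan-1-ol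
Product: 8 (1R,2R,3S)-2,3-dimethyl-1-[(2S)-oxiran-2-yl]-2-(prop-2-en-1-yl)cyclopentan-1-ol
Conditions: VO(acac)2 (5 mol%), t-BuOOH, CH2Cl2, 0 °C → rt
Reagents that add atoms: tert-butyl hydroperoxide, CC(C)(C)OO
Why: Hydroxyl-directed vanadium-catalysed epoxidation acts only on the allylic alcohol (the allyl group lies trans to OH and is not reached), and with an O–C–C=C dihedral near 45° and the bulky quaternary C5 arm turned away from the metal the oxygen should be delivered to the face that makes the oxirane carbon S.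

**Step 4**
Reactants: 8 (1R,2R,3S)-2,3-dimethyl-1-[(2S)-oxiran-2-yl]-2-(prop-2-en-1-yl)cyclopentan-1-ol
Product: 9 (2R,3R,4S)-2-(hydroxymethyl)-3,4-dimethyl-3-(prop-2-en-1-yl)cyclohexan-1-one
Conditions: BF3·OEt2 (0.3 equiv), CH2Cl2, −78 → −30 °C; aq NaHCO3
Reagents that add atoms: none
Why: BF3 binds the oxirane oxygen and weakens the C10–O bond; the ring bond C1–C5, held antiperiplanar to it, shifts to C10 while the carbinol oxygen becomes the C1 carbonyl, and proton transfer releases the β-hydroxy ketone and the Lewis acid. The closest known reaction type is the Lewis acid-promoted semipinacol rearrangement of 2,3-epoxy alcohols (1-oxiranylcycloalkanols) to 2-(hydroxyalkyl)cycloalkanones. Ring A is not closed end to end but formed by ring enlargement, a suprafacial 1,2-alkyl shift that inserts the exocyclic carbon C10 between C1 and C5 (five- to six-membered). The new stereocentre C10 is set by the S configuration of the oxirane carbon, because C5 attacks from the rear (inversion at C10, retention at C5), which places C9 trans to the allyl group; this is also the equatorial, more stable epimer, so a C10 epimer can drift to it by enolisation. The step needs migration of C5 instead of C2 and opening at C10 instead of C9: the fully substituted C5 has the higher migratory aptitude, and only C10 is adjacent to the carbinol carbon that supplies the electron push. Cold, sub-stoichiometric Lewis acid and a bicarbonate quench should hold back retro-aldol loss of formaldehyde and dehydration.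

**Step 5**
Reactants: 9 (2R,3R,4S)-2-(hydroxymethyl)-3,4-dimethyl-3-(prop-2-en-1-yl)cyclohexan-1-one
Product: 10 (1S,2R,3R,4S)-2-(hydroxymethyl)-3,4-dimethyl-3-(prop-2-en-1-yl)cyclohexan-1-ol
Conditions: Me4NBH(OAc)3, MeCN–AcOH, −30 °C
Reagents that add atoms: none
Why: Saksena–Evans reduction, in which the primary hydroxyl binds the triacetoxyborohydride and delivers hydride to the carbonyl face on its own side (axial attack), giving the equatorial C1 alcohol trans to C9, whereas an external hydride would be turned away by the axial C5 methyl.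

**Step 6**
Reactants: 10 (1S,2R,3R,4S)-2-(hydroxymethyl)-3,4-dimethyl-3-(prop-2-en-1-yl)cyclohexan-1-ol
Product: 11 bis(triethylsilyl) ether of 10
Conditions: Et3SiCl, imidazole, DMF, 0 °C → rt
Reagents that add atoms: chlorotriethylsilane, CC[Si](Cl)(CC)CC
Why: Routine silylation of both hydroxyl groups, with no stereocentre affected.

**Step 7**
Reactants: 11 bis(triethylsilyl) ether of 10
Product: 12 (1S,2R,3S,6S)-2,3-dimethyl-2-(prop-2-en-1-yl)-6-[(triethylsilyl)oxy]cyclohexane-1-carbaldehyde
Conditions: (COCl)2, DMSO, CH2Cl2, −78 → −30 °C; Et3N, → 0 °C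
Reagents that add atoms: none
Why: Under Swern conditions a primary triethylsilyl ether is cleaved by the chlorosulfonium reagent and oxidised in situ while the secondary silyl ether is inert, giving the aldehyde directly with its formyl group in the stable equatorial position at C10.

**Step 8**
Reactants: 12 (1S,2R,3S,6S)-2,3-dimethyl-2-(prop-2-en-1-yl)-6-[(triethylsilyl)oxy]cyclohexane-1-carbaldehyde; 6 vinylmagnesium bromide
Product: 13 (1R)-1-[(1R,2R,3S,6S)-2,3-dimethyl-2-(prop-2-en-1-yl)-6-[(triethylsilyl)oxy]cyclohexyl]prop-2-en-1-ol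
Conditions: THF, −78 °C; aq NH4Cl
Reagents that add atoms: none
Why: Grignard 1,2-addition under Felkin–Anh control, in which vinyl approaches anti to the quaternary C5 substituent and past the C10 hydrogen, should set C9 as the 9α (R) carbinol that becomes equatorial in ring B.

**Step 9**
Reactants: 13 (1R)-1-[(1R,2R,3S,6S)-2,3-dimethyl-2-(prop-2-en-1-yl)-6-[(triethylsilyl)oxy]cyclohexyl]prop-2-en-1-ol
Product: 14 (1R,4aR,5S,8S,8aR)-4a,5-dimethyl-8-[(triethylsilyl)oxy]-1,4,4a,5,6,7,8,8a-octahydronaphthalen-1-ol (trans-fused; C7=C8 alkene, 9α-OH, 1α-OSiEt3)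
Conditions: second-generation Grubbs catalyst (3 mol%), CH2Cl2, 40 °C
Reagents that add atoms: none
Why: Ring-closing metathesis of the allyl and vinyl groups, held trans-diequatorial on ring A, closes the trans-fused cyclohexene ring B with loss of ethene and without change at any stereocentre.

**Step 10**
Reactants: 14 (1R,4aR,5S,8S,8aR)-4a,5-dimethyl-8-[(triethylsilyl)oxy]-1,4,4a,5,6,7,8,8a-octahydronaphthalen-1-ol
Product: 15 7α,8α-epoxide of 14 (oxirane cis to the 9α-OH, anti to the C5 methyl)
Conditions: mCPBA, NaHCO3, CH2Cl2, 0 °C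
Reagents that add atoms: 3-chloroperbenzoic acid, OOC(=O)c1cccc(Cl)c1
Why: Peracid epoxidation directed by hydrogen bonding to the pseudo-equatorial 9α-hydroxyl (Henbest effect), reinforced by the axial C5 methyl shielding the β face, gives the 7α,8α-epoxide.

**Step 11**
Reactants: 15 7α,8α-epoxide of 14
Product: 16 9-O-tert-butyldimethylsilyl ether of 15
Conditions: TBSOTf, 2,6-lutidine, CH2Cl2, −78 °C
Reagents that add atoms: tert-butyldimethylsilyl trifluoromethanesulfonate, CC(C)(C)[Si](C)(C)OS(=O)(=O)C(F)(F)F
Why: Silylation with the silyl triflate and a hindered base at low temperature caps the C9 hydroxyl without forming an alkoxide (no silyl migration, oxirane untouched), so that C8 will carry the only free hydroxyl after ring opening.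

**Step 12**
Reactants: 16 9-O-tert-butyldimethylsilyl ether of 15; 17 isopropenylmagnesium bromide
Product: 18 7β-isopropenyl-8α-hydroxy-9α-(tert-butyldimethylsilyloxy)-1α-(triethylsilyloxy)-4β,5β-dimethyl-10αH-decalin
Conditions: CuI (20 mol%), THF, −30 → 0 °C; aq NH4Cl
Reagents that add atoms: none
Why: Copper-catalysed Grignard opening of the epoxide follows the Fürst–Plattner rule, since only attack at C7 from the β face leads to the trans-diaxial chair product and C8 is further shielded by the adjacent silyloxy group, so inversion at C7 sets the 7β-isopropenyl group and leaves the 8α-hydroxyl.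

**Step 13**
Reactants: 18 7β-isopropenyl-8α-ol; 19 angelic acid ((2Z)-2-methylbut-2-enoic acid)
Product: 21 8-O-angelate of 18, via mixed anhydride 20 (not isolated)
Conditions: 2,4,6-trichlorobenzoyl chloride, Et3N, toluene, rt; then 18, 80 °C
Reagents that add atoms: none
Why: Yamaguchi-type esterification through the mixed 2,4,6-trichlorobenzoic anhydride 20 acylates hindered secondary alcohols with angelic acid without a nucleophilic catalyst, which avoids isomerisation of the Z double bond to the tiglate and leaves C8 unchanged.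

**Step 14**
Reactants: 21 8-O-angelate of 18
Product: 22 1α-alcohol (21 without the triethylsilyl group)
Conditions: PPTS, MeOH–CH2Cl2, 0 °C → rt
Reagents that add atoms: none
Why: Mild acid methanolysis removes the secondary triethylsilyl ether much faster than the hindered tert-butyldimethylsilyl ether, and the ester and the isopropenyl group are inert.

**Step 15**
Reactants: 22 1α-alcohol; 23 acetic anhydride
Product: 24 1-O-acetate of 22
Conditions: pyridine, DMAP (cat.), CH2Cl2, rt
Reagents that add atoms: none
Why: Standard acylation of the equatorial C1 alcohol with acetic anhydride under nucleophilic catalysis.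

**Step 16**
Reactants: 24 1-O-acetate of 22
Product: 25 1α-acetoxy-8α-angeloyloxy-eremophil-11-en-9α-ol
Conditions: HF·pyridine, pyridine, THF, 0 °C → rt
Reagents that add atoms: none
Why: Buffered hydrogen fluoride–pyridine cleaves the remaining silyl ether under non-basic conditions, so neither ester should migrate to the liberated C9 hydroxyl.

**Step 17**
Reactants: 25 1α-acetoxy-8α-angeloyloxy-eremophil-11-en-9α-ol
Product: 26 (1S,4S,5R,7R,8R,10S)-1-acetoxy-8-[(2Z)-2-methylbut-2-enoyloxy]eremophil-11-en-9-one (target, CNP0138236.2)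
Conditions: Dess–Martin periodinane, NaHCO3, CH2Cl2, 0 °C → rt
Reagents that add atoms: none
Why: Dess–Martin oxidation of the secondary alcohol under buffered, non-basic conditions forms the C9 ketone last, so the epimerisable centres C8 and C10 that flank it are never exposed to base.

**Compound list**
1 | 2-methylcyclopent-2-en-1-one | CC1=CCCC1=O | starting material
2 | trimethylaluminium | C[Al](C)C | starting material
3 | allyl bromide | C=CCBr | starting material
4 | {[(3S)-2,3-dimethylcyclopent-1-en-1-yl]oxy}dimethylaluminium (aluminium enolate) | C[C@H]1CCC(O[Al](C)C)=C1C | intermediate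
5 | (2R,3S)-2,3-dimethyl-2-(prop-2-en-1-yl)cyclopentan-1-one | C=CC[C@@]1(C)C(=O)CC[C@@H]1C | intermediate
6 | vinylmagnesium bromide | C=C[Mg]Br | starting material
7 | (1S,2R,3S)-1-ethenyl-2,3-dimethyl-2-(prop-2-en-1-yl)cyclopentan-1-ol | C=CC[C@@]1(C)[C@@](O)(C=C)CC[C@@H]1C | intermediate
8 | (1R,2R,3S)-2,3-dimethyl-1-[(2S)-oxiran-2-yl]-2-(prop-2-en-1-yl)cyclopentan-1-ol | C=CC[C@@]1(C)[C@@](O)([C@@H]2CO2)CC[C@@H]1C | intermediate
9 | (2R,3R,4S)-2-(hydroxymethyl)-3,4-dimethyl-3-(prop-2-en-1-yl)cyclohexan-1-one | C=CC[C@@]1(C)[C@H](CO)C(=O)CC[C@@H]1C | intermediate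
10 | (1S,2R,3R,4S)-2-(hydroxymethyl)-3,4-dimethyl-3-(prop-2-en-1-yl)cyclohexan-1-ol | C=CC[C@@]1(C)[C@H](CO)[C@@H](O)CC[C@@H]1C | intermediate
11 | bis(triethylsilyl) ether of 10 | C=CC[C@@]1(C)[C@H](CO[Si](CC)(CC)CC)[C@@H](O[Si](CC)(CC)CC)CC[C@@H]1C | intermediate
12 | (1S,2R,3S,6S)-2,3-dimethyl-2-(prop-2-en-1-yl)-6-[(triethylsilyl)oxy]cyclohexane-1-carbaldehyde | C=CC[C@@]1(C)[C@H](C=O)[C@@H](O[Si](CC)(CC)CC)CC[C@@H]1C | intermediate
13 | (1R)-1-[(1R,2R,3S,6S)-2,3-dimethyl-2-(prop-2-en-1-yl)-6-[(triethylsilyl)oxy]cyclohexyl]prop-2-en-1-ol | C=CC[C@@]1(C)[C@H]([C@H](O)C=C)[C@@H](O[Si](CC)(CC)CC)CC[C@@H]1C | intermediate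
14 | (1R,4aR,5S,8S,8aR)-4a,5-dimethyl-8-[(triethylsilyl)oxy]-1,4,4a,5,6,7,8,8a-octahydronaphthalen-1-ol | C=1C[C@@]2(C)[C@H]([C@H](O)C=1)[C@@H](O[Si](CC)(CC)CC)CC[C@@H]2C | intermediate
15 | 7α,8α-epoxide of 14 (9α-OH, 1α-OSiEt3) | [C@@H]13C[C@@]2(C)[C@H]([C@H](O)[C@@H]1O3)[C@@H](O[Si](CC)(CC)CC)CC[C@@H]2C | intermediate
16 | 9-O-tert-butyldimethylsilyl ether of 15 | [C@@H]13C[C@@]2(C)[C@H]([C@H](O[Si](C)(C)C(C)(C)C)[C@@H]1O3)[C@@H](O[Si](CC)(CC)CC)CC[C@@H]2C | intermediate
17 | isopropenylmagnesium bromide | C=C(C)[Mg]Br | starting material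
18 | 7β-isopropenyl-8α-hydroxy-9α-(tert-butyldimethylsilyloxy)-1α-(triethylsilyloxy)-4β,5β-dimethyl-10αH-decalin | C=C(C)[C@H]1C[C@@]2(C)[C@H]([C@H](O[Si](C)(C)C(C)(C)C)[C@@H]1O)[C@@H](O[Si](CC)(CC)CC)CC[C@@H]2C | intermediate
19 | angelic acid, (2Z)-2-methylbut-2-enoic acid | C/C=C(/C)C(=O)O | starting material
20 | angelic 2,4,6-trichlorobenzoic anhydride (mixed anhydride) | C/C=C(/C)C(=O)OC(=O)c1c(Cl)cc(Cl)cc1Cl | intermediate
21 | 8-O-angelate of 18 | C=C(C)[C@H]1C[C@@]2(C)[C@H]([C@H](O[Si](C)(C)C(C)(C)C)[C@@H]1OC(=O)/C(C)=C\C)[C@@H](O[Si](CC)(CC)CC)CC[C@@H]2C | intermediate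
22 | 1α-alcohol (21 without the triethylsilyl group) | C=C(C)[C@H]1C[C@@]2(C)[C@H]([C@H](O[Si](C)(C)C(C)(C)C)[C@@H]1OC(=O)/C(C)=C\C)[C@@H](O)CC[C@@H]2C | intermediate
23 | acetic anhydride | CC(=O)OC(C)=O | starting material
24 | 1-O-acetate of 22 | C=C(C)[C@H]1C[C@@]2(C)[C@H]([C@H](O[Si](C)(C)C(C)(C)C)[C@@H]1OC(=O)/C(C)=C\C)[C@@H](OC(C)=O)CC[C@@H]2C | intermediate
25 | 1α-acetoxy-8α-angeloyloxy-eremophil-11-en-9α-ol | C=C(C)[C@H]1C[C@@]2(C)[C@H]([C@H](O)[C@@H]1OC(=O)/C(C)=C\C)[C@@H](OC(C)=O)CC[C@@H]2C | intermediate
26 | (1S,4S,5R,7R,8R,10S)-1-acetoxy-8-[(2Z)-2-methylbut-2-enoyloxy]eremophil-11-en-9-one | C=C(C)[C@H]1C[C@@]2(C)[C@H](C(=O)[C@@H]1OC(=O)/C(C)=C\C)[C@@H](OC(C)=O)CC[C@@H]2C | target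

**Step count.** Total: 17 steps. Longest linear sequence: 17 steps (the route is fully linear).

**Steps most likely to fail**

Step 4 (key step). The activated oxirane may be opened at its primary carbon by external nucleophiles, the ring CH2 (C2) may compete in the shift, or the aldol-type product may lose formaldehyde by retro-aldol cleavage before isolation. The fallback replaces the oxirane opening by a sulfonate leaving group and an aluminium-promoted pinacol-type shift; it sets out from 8 and comes back at 9. The oxirane of 8 is opened at C9 with 4-methoxyphenol (K2CO3, DMF, 80 °C) to give the diol aryl ether F1. The secondary C10 hydroxyl is then mesylated (MsCl, Et3N, CH2Cl2, 0 °C) to give the mesylate F2. Et3Al (CH2Cl2, −78 °C) forms the aluminium alkoxide of the tertiary carbinol and drives the anti 1,2-shift of C5 with inversion at C10 to the aryloxymethyl ketone F3. (NH4)2Ce(NO3)6 in aqueous MeCN removes the aryl group and gives 9.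

Step 12. The isopropenyl nucleophile must enter at C7 syn-axial to the C5 methyl group, so the opening may be slow and give way to halohydrin formation or Lewis acid rearrangement of the epoxide. The fallback uses a slim sp-carbon nucleophile and then builds the isopropenyl group; it sets out from 16 and comes back at 18. LiC≡CSiMe3 with BF3·OEt2 (THF, −78 °C) opens the epoxide trans-diaxially to the silylalkynyl alcohol F4. K2CO3 in MeOH removes the C-silyl group to give the terminal alkyne F5. Negishi carboalumination (AlMe3, Cp2ZrCl2 cat., CH2Cl2) adds methyl to the internal alkyne carbon, and protonolysis of the vinylalane gives 18.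

Step 13. Acylation of the hindered axial C8 hydroxyl may be slow, and on prolonged heating the Z double bond of the angeloyl unit may isomerise to the E (tigloyl) form. The fallback builds the Z alkene on the ester instead of carrying it in; it sets out from 18 and comes back at 21. Coupling with 2-[bis(2,2,2-trifluoroethoxy)phosphoryl]propanoic acid (DCC, DMAP, CH2Cl2) gives the phosphonate ester F6. Still–Gennari olefination with acetaldehyde (KN(SiMe3)2, 18-crown-6, THF, −78 °C) then gives the Z-2-methylbut-2-enoate 21.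

**Further compounds**
F1 | step 4 | diol aryl ether: 8 opened at C9 by 4-methoxyphenol (secondary OH at C10, configuration retained) | C=CC[C@@]1(C)[C@@](O)([C@@H](O)COc2ccc(OC)cc2)CC[C@@H]1C
F2 | step 4 | C10 methanesulfonate of F1 | C=CC[C@@]1(C)[C@@](O)([C@@H](OS(C)(=O)=O)COc2ccc(OC)cc2)CC[C@@H]1C
F3 | step 4 | (2R,3R,4S)-2-[(4-methoxyphenoxy)methyl]-3,4-dimethyl-3-(prop-2-en-1-yl)cyclohexan-1-one | C=CC[C@@]1(C)[C@H](COc2ccc(OC)cc2)C(=O)CC[C@@H]1C
F4 | step 12 | 7β-[(trimethylsilyl)ethynyl]-8α-ol (9α-OTBS, 1α-OSiEt3) | C[Si](C)(C)C#C[C@H]1C[C@@]2(C)[C@H]([C@H](O[Si](C)(C)C(C)(C)C)[C@@H]1O)[C@@H](O[Si](CC)(CC)CC)CC[C@@H]2C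
F5 | step 12 | 7β-ethynyl-8α-ol (9α-OTBS, 1α-OSiEt3) | C#C[C@H]1C[C@@]2(C)[C@H]([C@H](O[Si](C)(C)C(C)(C)C)[C@@H]1O)[C@@H](O[Si](CC)(CC)CC)CC[C@@H]2C
F6 | step 13 | 8-O-{2-[bis(2,2,2-trifluoroethoxy)phosphoryl]propanoate} of 18 (epimers at the phosphonate-bearing carbon) | C=C(C)[C@H]1C[C@@]2(C)[C@H]([C@H](O[Si](C)(C)C(C)(C)C)[C@@H]1OC(=O)C(C)P(=O)(OCC(F)(F)F)OCC(F)(F)F)[C@@H](O[Si](CC)(CC)CC)CC[C@@H]2C
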